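**Retrosynthetic overview**
- The route rests on the fully substituted benzoquinone ring, numbered Q1 (C=O), Q2 (indol-3-yl), Q3 (O), Q4 (C=O), Q5 (indol-3-yl), Q6 (O). The para carbons Q1/Q4 are traced back to a chromium carbene carbon and one CO ligand, Q2–Q3 to an indolyl ynol ether, and Q5–Q6 to the alkenyl group of the carbene.
- Target 24 ← ethoxy/hydroxy quinone 23 (OEt/OOH exchange) ← symmetric diethoxyquinone 21 (mono-saponification) ← 20 (N-desilylation) ← hexasubstituted 4-methoxyphenol 19 (oxidative demethylation).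
- 19 ← carbene complex 17 + ynol ether 12 + CO (benzannulation forming Q1–Q2, Q3–Q4 and Q4–Q5). This is the only ring formed; both indole rings are bought intact.
- Both partners come from 12: used directly as the alkyne, and converted to 17 by syn-hydrostannation, Sn–Li exchange, Cr(CO)6 and O-methylation.
- 12 ← 5-bromoindole by N-silylation, prenylation through an arylcopper, C3 iodination and Negishi coupling with an ethoxyethynylzinc reagent.

Key step: step 7

Assumption: the target is symmetric apart from OH versus OOH, so Q3 and Q6 are equivalent. Both therefore carry ethoxy as a spectator group (Q6 ethoxy in place of methoxy), which lets one ynol ether serve both halves and fixes the alkene geometry of the carbene.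

**Route**

Step 1
Reactants: 1 5-bromoindole
Product: 3 5-bromo-1-(triisopropylsilyl)-1H-indole, via sodium 5-bromoindolide 2 (not isolated)
Conditions: NaH, THF, 0 °C; then i-Pr3SiCl, 0 °C → rt
Reagents that add atoms: chlorotriisopropylsilane, CC(C)[Si](Cl)(C(C)C)C(C)C
Why: N-silylation of the sodium indolide; the bulky silyl group removes the N–H and shields C2 in the later organometallic steps.

Step 2
Reactants: 3 5-bromo-1-(triisopropylsilyl)-1H-indole; 4 1-bromo-3-methylbut-2-ene (prenyl bromide)
Product: 7 5-(3-methylbut-2-enyl)-1-(triisopropylsilyl)-1H-indole, via aryllithium 5 (not isolated), via arylcopper 6 (not isolated)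
Conditions: t-BuLi (2 equiv), THF, −78 °C; CuBr·SMe2, −78 → −40 °C; 4, −40 → 0 °C
Reagents that add atoms: none
Why: Bromine–lithium exchange at −78 °C outruns any deprotonation, and the arylcopper should alkylate prenyl bromide at its unhindered primary carbon (copper-mediated allylic substitution) to give the linear prenyl group.

Step 3
Reactants: 7 5-(3-methylbut-2-enyl)-1-(triisopropylsilyl)-1H-indole
Product: 8 3-iodo-5-(3-methylbut-2-enyl)-1-(triisopropylsilyl)-1H-indole
Conditions: NIS, DMF, 0 °C → rt, dark
Reagents that add atoms: N-iodosuccinimide, O=C1CCC(=O)N1I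
Why: Electrophilic aromatic iodination at C3, the enamine-like position of the N-silylindole, which should react much faster than the trisubstituted alkene while C2 is shielded by the silyl group.

Step 4
Reactants: 8 3-iodo-5-(3-methylbut-2-enyl)-1-(triisopropylsilyl)-1H-indole; 9 ethoxyethyne
Product: 12 3-(ethoxyethynyl)-5-(3-methylbut-2-enyl)-1-(triisopropylsilyl)-1H-indole, via lithium ethoxyacetylide 10 (not isolated), via chloro(ethoxyethynyl)zinc 11 (not isolated)
Conditions: 9, n-BuLi, THF, −78 °C; ZnCl2, −78 → 0 °C; 8, Pd(PPh3)4 (5 mol%), rt; chromatography on Et3N-deactivated silica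
Reagents that add atoms: none
Why: Negishi coupling of an alkynylzinc with an aryl iodide proceeds at room temperature under zerovalent palladium, mild enough for the heat- and acid-sensitive aryl ynol ether.

Step 5
Reactants: 12 3-(ethoxyethynyl)-5-(3-methylbut-2-enyl)-1-(triisopropylsilyl)-1H-indole
Product: 13 tributyl{(E)-1-ethoxy-2-[5-(3-methylbut-2-enyl)-1-(triisopropylsilyl)indol-3-yl]ethenyl}stannane (ethoxy and indolyl cis)
Conditions: Bu3SnH (slow addition), Pd(PPh3)4 (2 mol%), THF, 0 °C → rt; filtration through basic alumina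
Reagents that add atoms: tributylstannane, CCCC[SnH](CCCC)CCCC
Why: Palladium-catalysed syn-hydrostannation of 1-alkoxyalkynes places tin on the oxygen-bearing carbon and hydrogen cis to it, which fixes the alkene geometry with indolyl and ethoxy on the same side.

Step 6
Reactants: 13 the (E)-α-ethoxyvinylstannane; 14 Cr(CO)6
Product: 17 pentacarbonyl{(Z)-2-ethoxy-1-methoxy-3-[5-(3-methylbut-2-enyl)-1-(triisopropylsilyl)indol-3-yl]prop-2-enylidene}chromium, via vinyllithium 15 (not isolated), via lithium acylchromate 16 (not isolated)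
Conditions: n-BuLi (1.0 equiv), THF, −78 °C; Cr(CO)6, −78 → 0 °C; solvent exchange; Me3OBF4, CH2Cl2, 0 °C
Reagents that add atoms: trimethyloxonium tetrafluoroborate, C[O+](C)C.F[B-](F)(F)F
Why: Tin–lithium exchange with retention gives a configurationally stable α-ethoxyvinyllithium that adds to a CO ligand, and O-methylation of the acylchromate completes a Fischer carbene synthesis of the kind known for α-alkoxyvinyl complexes.

Step 7
Reactants: 17 the alkenyl(methoxy)carbene chromium complex; 12 3-(ethoxyethynyl)-5-(3-methylbut-2-enyl)-1-(triisopropylsilyl)-1H-indole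
Product: 19 2,5-diethoxy-4-methoxy-3,6-bis[5-(3-methylbut-2-enyl)-1-(triisopropylsilyl)indol-3-yl]phenol, via tricarbonylchromium arene complex 18 (not isolated)
Conditions: THF (0.05 M), 55 °C, Ar, slow addition of 12 (1.3 equiv); then air, rt
Reagents that add atoms: none
Why: Proposed new method: the ynol ether is expected to enter the chromium–carbene bond, after thermal loss of one CO or by direct attack of its nucleophilic indolyl-bearing carbon on the electrophilic carbene carbon, giving an ethoxy-stabilised dienylcarbene (bond Q1–Q2), and CO insertion then gives a chromium-bound dienylketene (bond Q3–Q4). The six-membered ring closes by thermal 6π-electrocyclisation of that dienylketene (bond Q4–Q5), and enolisation of the cyclohexadienone gives the phenol as its Cr(CO)3 complex 18, which air sets free. The closest known reaction types are the Dötz benzannulation of alkenyl(alkoxy)carbene complexes of zerovalent chromium with internal alkynes, the insertion of ynamines into such complexes with the same polarity, and the thermal cyclisation of dienylcarbene complexes to ortho-alkoxyphenols; a heteroaryl-substituted 1-alkoxyalkyne has not been combined with an α-alkoxy-β-indolyl alkenyl carbene in this way. No stereocentre is formed. The step needs insertion with the indolyl carbon bonding to the carbene carbon, which puts the two indoles para, and this must come from the polarisation of the ynol ether against its steric bias; it also needs the hydrogen at Q5 to point inward for ring closure, which the geometry set in step 5 provides.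

Step 8
Reactants: 19 2,5-diethoxy-4-methoxy-3,6-bis[5-(3-methylbut-2-enyl)-1-(triisopropylsilyl)indol-3-yl]phenol
Product: 20 2,5-diethoxy-3,6-bis[5-(3-methylbut-2-enyl)-1-(triisopropylsilyl)indol-3-yl]cyclohexa-2,5-diene-1,4-dione
Conditions: (NH4)2Ce(NO3)6 (2.2 equiv), MeCN/THF/H2O, 0 °C, short contact; NaHCO3 quench
Reagents that add atoms: water, O
Why: Oxidative demethylation of a 4-methoxyphenol by tetravalent cerium (two-electron oxidation, water adds at Q1, methanol leaves); the hydroquinone monoether is far easier to oxidise than the N-silylindoles or the prenyl alkenes.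

Step 9
Reactants: 20 the bis-silylated diethoxyquinone
Product: 21 2,5-diethoxy-3,6-bis[5-(3-methylbut-2-enyl)-1H-indol-3-yl]cyclohexa-2,5-diene-1,4-dione
Conditions: Bu4NF, AcOH (1:1), THF, 0 °C → rt
Reagents that add atoms: none
Why: Fluoride cleaves both N–Si bonds, and the acetic acid buffer protonates the indolide and keeps hydroxide away from the vinylogous esters.

Step 10
Reactants: 21 the diethoxyquinone
Product: 23 2-ethoxy-5-hydroxy-3,6-bis[5-(3-methylbut-2-enyl)-1H-indol-3-yl]cyclohexa-2,5-diene-1,4-dione, via sodium hydroxyquinonate 22 (not isolated)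
Conditions: NaOH (1.5 equiv), THF/EtOH/H2O, 0 °C → rt; then cold aq. HCl to pH 3
Reagents that add atoms: sodium hydroxide, [Na+].[OH-]
Why: Saponification of one vinylogous ester by addition–elimination of hydroxide; the delocalised hydroxyquinone anion deactivates the second ethoxy-bearing carbon, and the symmetric substrate can give only one monoether.

Step 11
Reactants: 23 the ethoxy/hydroxy quinone
Product: 24 hydroperoxycochliodinol, 2-hydroperoxy-5-hydroxy-3,6-bis[5-(3-methylbut-2-enyl)-1H-indol-3-yl]cyclohexa-2,5-diene-1,4-dione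
Conditions: H2O2·urea (5 equiv), Zn(OSO2CF3)2 (20 mol%), MeCN, 0 °C → rt, dark; aqueous wash without reducing agents
Reagents that add atoms: hydrogen peroxide as its urea adduct, NC(N)=O.OO
Why: Proposed new method: the Q3 hydroxyl hydrogen-bonds (or chelates zinc) to the neighbouring carbonyl Q4, which belongs to the vinylogous ester O=Q4–Q5=Q6–OEt, so H2O2 should add at Q6 and ethanol leave by addition–elimination while the hydroxy-bearing carbon is not activated in the same way; the closest known reaction types are the acid-catalysed exchange of alkoxy groups on alkoxyquinones with alcohols, the formation of peroxy acids from esters or acids with H2O2, and the displacement of halide from halobenzoquinones by H2O2.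

**Compound list**

1 | 5-bromoindole | Brc1ccc2[nH]ccc2c1 | starting material
2 | sodium 5-bromoindol-1-ide | [Na+].Brc1ccc2[n-]ccc2c1 | intermediate
3 | 5-bromo-1-(triisopropylsilyl)-1H-indole | CC(C)[Si](C(C)C)(C(C)C)n1ccc2cc(Br)ccc21 | intermediate
4 | 1-bromo-3-methylbut-2-ene | CC(C)=CCBr | starting material
5 | 5-lithio-1-(triisopropylsilyl)indole | [Li]c1ccc2c(ccn2[Si](C(C)C)(C(C)C)C(C)C)c1 | intermediate
6 | [1-(triisopropylsilyl)indol-5-yl]copper | [Cu]c1ccc2c(ccn2[Si](C(C)C)(C(C)C)C(C)C)c1 | intermediate
7 | 5-(3-methylbut-2-enyl)-1-(triisopropylsilyl)-1H-indole | CC(C)=CCc1ccc2c(ccn2[Si](C(C)C)(C(C)C)C(C)C)c1 | intermediate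
8 | 3-iodo-5-(3-methylbut-2-enyl)-1-(triisopropylsilyl)-1H-indole | CC(C)=CCc1ccc2c(c1)c(I)cn2[Si](C(C)C)(C(C)C)C(C)C | intermediate
9 | ethoxyethyne | CCOC#C | starting material
10 | lithium ethoxyacetylide | CCOC#C[Li] | intermediate
11 | chloro(ethoxyethynyl)zinc | CCOC#C[Zn]Cl | intermediate
12 | 3-(ethoxyethynyl)-5-(3-methylbut-2-enyl)-1-(triisopropylsilyl)-1H-indole | CCOC#Cc1cn([Si](C(C)C)(C(C)C)C(C)C)c2ccc(CC=C(C)C)cc12 | intermediate
13 | tributyl{(E)-1-ethoxy-2-[5-(3-methylbut-2-enyl)-1-(triisopropylsilyl)indol-3-yl]ethenyl}stannane | CCO/C([Sn](CCCC)(CCCC)CCCC)=C\c1cn([Si](C(C)C)(C(C)C)C(C)C)c2ccc(CC=C(C)C)cc12 | intermediate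
14 | Cr(CO)6, hexacarbonylchromium | O=C=[Cr](=C=O)(=C=O)(=C=O)(=C=O)=C=O | starting material
15 | (Z)-1-ethoxy-2-[5-(3-methylbut-2-enyl)-1-(triisopropylsilyl)indol-3-yl]ethenyllithium | CCO/C([Li])=C\c1cn([Si](C(C)C)(C(C)C)C(C)C)c2ccc(CC=C(C)C)cc12 | intermediate
16 | lithium pentacarbonyl{(Z)-2-ethoxy-3-[5-(3-methylbut-2-enyl)-1-(triisopropylsilyl)indol-3-yl]prop-2-enoyl}chromate | [Li+].[O-]C(=[Cr](=C=O)(=C=O)(=C=O)(=C=O)=C=O)/C(OCC)=C/c1cn([Si](C(C)C)(C(C)C)C(C)C)c2ccc(CC=C(C)C)cc12 | intermediate
17 | pentacarbonyl{(Z)-2-ethoxy-1-methoxy-3-[5-(3-methylbut-2-enyl)-1-(triisopropylsilyl)indol-3-yl]prop-2-enylidene}chromium | COC(=[Cr](=C=O)(=C=O)(=C=O)(=C=O)=C=O)/C(OCC)=C/c1cn([Si](C(C)C)(C(C)C)C(C)C)c2ccc(CC=C(C)C)cc12 | intermediate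
18 | tricarbonyl(η6-arene)chromium complex of phenol 19 (written as arene plus Cr(CO)3 fragment) | CCOc1c(O)c(-c2cn([Si](C(C)C)(C(C)C)C(C)C)c3ccc(CC=C(C)C)cc23)c(OCC)c(OC)c1-c1cn([Si](C(C)C)(C(C)C)C(C)C)c2ccc(CC=C(C)C)cc12.O=C=[Cr](=C=O)=C=O | intermediate
19 | 2,5-diethoxy-4-methoxy-3,6-bis[5-(3-methylbut-2-enyl)-1-(triisopropylsilyl)indol-3-yl]phenol | CCOc1c(O)c(-c2cn([Si](C(C)C)(C(C)C)C(C)C)c3ccc(CC=C(C)C)cc23)c(OCC)c(OC)c1-c1cn([Si](C(C)C)(C(C)C)C(C)C)c2ccc(CC=C(C)C)cc12 | intermediate
20 | 2,5-diethoxy-3,6-bis[5-(3-methylbut-2-enyl)-1-(triisopropylsilyl)indol-3-yl]cyclohexa-2,5-diene-1,4-dione | CCOC1=C(c2cn([Si](C(C)C)(C(C)C)C(C)C)c3ccc(CC=C(C)C)cc23)C(=O)C(OCC)=C(c2cn([Si](C(C)C)(C(C)C)C(C)C)c3ccc(CC=C(C)C)cc23)C1=O | intermediate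
21 | 2,5-diethoxy-3,6-bis[5-(3-methylbut-2-enyl)-1H-indol-3-yl]cyclohexa-2,5-diene-1,4-dione | CCOC1=C(c2c[nH]c3ccc(CC=C(C)C)cc23)C(=O)C(OCC)=C(c2c[nH]c3ccc(CC=C(C)C)cc23)C1=O | intermediate
22 | sodium salt of 23 (hydroxyquinonate) | [Na+].CCOC1=C(c2c[nH]c3ccc(CC=C(C)C)cc23)C(=O)C([O-])=C(c2c[nH]c3ccc(CC=C(C)C)cc23)C1=O | intermediate
23 | 2-ethoxy-5-hydroxy-3,6-bis[5-(3-methylbut-2-enyl)-1H-indol-3-yl]cyclohexa-2,5-diene-1,4-dione | CCOC1=C(c2c[nH]c3ccc(CC=C(C)C)cc23)C(=O)C(O)=C(c2c[nH]c3ccc(CC=C(C)C)cc23)C1=O | intermediate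
24 | hydroperoxycochliodinol | CC(C)=CCc1ccc2[nH]cc(C3=C(O)C(=O)C(c4c[nH]c5ccc(CC=C(C)C)cc45)=C(OO)C3=O)c2c1 | target

**Step count**
Total steps: 11. Longest linear sequence: 11 (steps 1–11; compound 12 feeds both partners of step 7).

**Steps most likely to fail**

1. Step 7. The ynol ether may insert with the opposite orientation under steric control. The ethoxy-stabilised dienylcarbene may also be diverted before CO insertion, by uptake of a second alkyne or by cyclobutenone or five-membered-ring formation, or the new double bond may form with a geometry that prevents closure. The fallback uses known chemistry on a preformed quinone ring instead of the benzannulation. It sets out from 7: Bu4NF in THF removes the silyl group to give 5-(3-methylbut-2-enyl)-1H-indole F1. Two equivalents of F1 with tetrabromo-1,4-benzoquinone and Cs2CO3 in MeCN at rt (base-mediated addition–elimination of indole C3 on the bromoquinone, twice, para) should give 2,5-dibromo-3,6-bis[5-(3-methylbut-2-enyl)-1H-indol-3-yl]cyclohexa-2,5-diene-1,4-dione F2. NaOEt in EtOH/THF at 0 °C then replaces both bromides and the route is rejoined at 21.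

2. Step 11. Exchange may also occur at the hydroxy-bearing carbon, adventitious water may hydrolyse the ethoxy group instead, or the peroxide may oxidise the indole 2,3-bonds or the prenyl alkenes. The fallback replaces the alkoxy exchange by halide displacement, a substitution known for halobenzoquinones and H2O2. It sets out from 23: excess NaOH in aqueous THF/EtOH at 60 °C followed by acidification completes the saponification to the dihydroxyquinone cochliodinol F3. (COCl)2 (1 equiv) with catalytic DMF in CH2Cl2 at 0 °C converts one vinylogous acid into its acid chloride, 2-chloro-5-hydroxy-3,6-bis[5-(3-methylbut-2-enyl)-1H-indol-3-yl]cyclohexa-2,5-diene-1,4-dione F4, which is separated from unchanged F3 and any dichloride. F4 with ethereal H2O2 over solid NaHCO3 at 0 °C should give 24.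

3. Step 5. Tin may be delivered to the indolyl-bearing carbon, or the acid-labile α-stannyl enol ether may lose tin on isolation. The fallback replaces hydrometalation and transmetalation by deprotonation. It sets out from 12: semi-hydrogenation (H2, Pd/CaCO3 poisoned with Pb(OAc)2, quinoline, hexane) gives 3-[(Z)-2-ethoxyethenyl]-5-(3-methylbut-2-enyl)-1-(triisopropylsilyl)-1H-indole F5. Deprotonation at the oxygen-bearing vinyl carbon with t-BuLi in THF (−78 → −30 °C) gives the vinyllithium 15, which is carried on as in step 6.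

**Further compounds**

F1 | step 7 | 5-(3-methylbut-2-enyl)-1H-indole | CC(C)=CCc1ccc2[nH]ccc2c1
F2 | step 7 | 2,5-dibromo-3,6-bis[5-(3-methylbut-2-enyl)-1H-indol-3-yl]cyclohexa-2,5-diene-1,4-dione | O=C1C(Br)=C(c2c[nH]c3ccc(CC=C(C)C)cc23)C(=O)C(Br)=C1c1c[nH]c2ccc(CC=C(C)C)cc12
F3 | step 11 | cochliodinol, 2,5-dihydroxy-3,6-bis[5-(3-methylbut-2-enyl)-1H-indol-3-yl]cyclohexa-2,5-diene-1,4-dione | CC(C)=CCc1ccc2[nH]cc(C3=C(O)C(=O)C(c4c[nH]c5ccc(CC=C(C)C)cc45)=C(O)C3=O)c2c1
F4 | step 11 | 2-chloro-5-hydroxy-3,6-bis[5-(3-methylbut-2-enyl)-1H-indol-3-yl]cyclohexa-2,5-diene-1,4-dione | CC(C)=CCc1ccc2[nH]cc(C3=C(O)C(=O)C(c4c[nH]c5ccc(CC=C(C)C)cc45)=C(Cl)C3=O)c2c1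
F5 | step 5 | 3-[(Z)-2-ethoxyethenyl]-5-(3-methylbut-2-enyl)-1-(triisopropylsilyl)-1H-indole | CCO/C=C\c1cn([Si](C(C)C)(C(C)C)C(C)C)c2ccc(CC=C(C)C)cc12
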